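Plan (labdane numbering C1–C20)
- Cuts: C4–C18 (the CH2O carbon on the quaternary ring-A carbon) between an 18-nor-4(19)-ene decalin and an iodomethyl cinnamate; before that C8=C17 (from an 8-ol), C13–H/C13=C14 and C13–C16 (side chain grown from a δ-lactone), and C4–C5, C9–C10, C8–O (one polyene cyclisation).
- Forward: geranyl bromide is extended at both ends to a 1,6-enyne diene acid; gold(I) closes ring A (6-exo-dig), ring B (6-endo) and a C8–O–C13 δ-lactone in one step; lactone → methyl ketone → enoate → C13; the two halves are then joined at C4; dehydration gives C8=C17; one fluoride deprotection.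
- Enabling feature: C4 of ring A carries only a methyl (C19, axial) and the CH2O carbon (C18, equatorial) and lies 1,3 to the axial C10 methyl. A C4=C19 exocyclic methylene, which the alkyne-initiated cyclisation delivers directly, is therefore a latent tertiary C4 radical whose open face is the equatorial one.
- Stereochemistry: C5, C8, C9, C10 from the chiral gold catalyst (chair–chair, E-alkenes from geranyl bromide and the SeO2 oxidation); C13 from a chiral CuH catalyst; C4 by substrate control in the key step; the E-cinnamate from p-coumaric acid.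

Key step: step 14

Assumption: the sense of induction of the chiral copper hydride catalyst (step 10) is taken as written; if it proves opposite, the enantiomeric ligand is used. For the chiral gold catalyst (step 6), one calibration run settles the choice of enantiomer.

Step 1
Reactants: 1 geranyl bromide [(2E)-1-bromo-3,7-dimethylocta-2,6-diene]
Product: 2 methyl (4E)-5,9-dimethyldeca-4,8-dienoate
Conditions: LDA, MeOAc, THF, −78 °C; then 1, DMPU, −78 → −30 °C
Reagents that add atoms: methyl acetate, COC(C)=O (as its lithium enolate)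
Why: Ester enolate alkylation by SN2 at the primary allylic bromide keeps the E geometry and adds the two carbons that become C12 and C13.

Step 2
Reactants: 2 methyl (4E)-5,9-dimethyldeca-4,8-dienoate
Product: 3 methyl (4E,8E)-10-hydroxy-5,9-dimethyldeca-4,8-dienoate
Conditions: SeO2 (0.3 equiv), t-BuOOH (3 equiv), salicylic acid (0.1 equiv), CH2Cl2, 0 °C → rt
Reagents that add atoms: tert-butyl hydroperoxide, CC(C)(C)OO (oxygen source, relayed by catalytic selenium dioxide, O=[Se]=O)
Why: Selenium dioxide allylic oxidation (ene reaction then [2,3]-shift) should attack the terminal isopropylidene and oxidise its E-methyl selectively, which fixes the E geometry of the future C5=C10 alkene.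

Step 3
Reactants: 3 methyl (4E,8E)-10-hydroxy-5,9-dimethyldeca-4,8-dienoate
Product: 4 methyl (4E,8E)-10-bromo-5,9-dimethyldeca-4,8-dienoate
Conditions: CBr4, PPh3, CH2Cl2, −20 → 0 °C
Reagents that add atoms: carbon tetrabromide, BrC(Br)(Br)Br
Why: Appel bromination converts the primary allylic alcohol without allylic transposition or loss of alkene geometry.

Step 4
Reactants: 4 methyl (4E,8E)-10-bromo-5,9-dimethyldeca-4,8-dienoate; 5 (4-bromobut-1-yn-1-yl)trimethylsilane
Product: 7 methyl (4E,8E)-5,9-dimethyl-14-(trimethylsilyl)tetradeca-4,8-dien-13-ynoate, via Grignard reagent 6 (not isolated)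
Conditions: 5, Mg, THF, rt; then 4, Li2CuCl4 (5 mol %), THF, −78 → −20 °C
Reagents that add atoms: none
Why: Copper-catalysed Grignard cross-coupling (Kochi type) should substitute the primary allylic bromide at its α-carbon faster than the Grignard reagent adds to the methyl ester at low temperature, giving the three-CH2 spacing between alkyne and alkene that 6-exo-dig closure needs.

Step 5
Reactants: 7 methyl (4E,8E)-5,9-dimethyl-14-(trimethylsilyl)tetradeca-4,8-dien-13-ynoate
Product: 8 (4E,8E)-5,9-dimethyltetradeca-4,8-dien-13-ynoic acid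
Conditions: LiOH·H2O, THF/MeOH/H2O, rt; then 1 M HCl to pH 3
Reagents that add atoms: lithium hydroxide, [Li+].[OH-]
Why: Hydroxide saponifies the methyl ester and cleaves the alkynyl C–Si bond in the same pot, unveiling the terminal alkyne initiator and the carboxylic acid terminator.

Step 6
Reactants: 8 (4E,8E)-5,9-dimethyltetradeca-4,8-dien-13-ynoic acid
Product: 9 (4aS,6aR,10aR,10bS)-4a,10a-dimethyl-7-methylidenedodecahydro-3H-benzo[f]chromen-3-one (trans-decalin δ-lactone, C4=C19 exocyclic methylene)
Conditions: (MeO-DTBM-BIPHEP)(AuCl)2 (5 mol %, the enantiomer that delivers 9), AgSbF6 (5 mol %), m-xylene, rt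
Reagents that add atoms: none
Why: In this gold(I)-catalysed enantioselective alkyne-initiated polyene cyclisation, π-activation of the terminal alkyne triggers 6-exo-dig attack by the C5=C10 alkene, 6-endo attack by the C8=C9 alkene and anti capture of the C8 cation by the acid through chair–chair transition states, so the chiral digold catalyst should set C5, C8, C9 and C10 together (trans-decalin, equatorial C8–O, equatorial C9 chain) and protodeauration leaves the C4=C19 methylene.

Step 7
Reactants: 9 (4aS,6aR,10aR,10bS)-4a,10a-dimethyl-7-methylidenedodecahydro-3H-benzo[f]chromen-3-one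
Product: 10 4-[(1S,2S,4aR,8aR)-2-hydroxy-2,8a-dimethyl-5-methylidenedecahydronaphthalen-1-yl]butan-2-one
Conditions: MeLi (1.2 equiv), THF, −78 °C; H2O quench at −78 °C
Reagents that add atoms: methyllithium, [Li]C
Why: Methyllithium should add only once to the δ-lactone because the tetrahedral lithium hemiketal persists at −78 °C until work-up, giving the C13 methyl ketone (C16 introduced) and the free tertiary C8 alcohol.

Step 8
Reactants: 11 (diethoxyphosphoryl)acetic acid; 12 2-(trimethylsilyl)ethanol
Product: 13 2-(trimethylsilyl)ethyl (diethoxyphosphoryl)acetate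
Conditions: DCC, DMAP (cat.), CH2Cl2, 0 °C → rt
Reagents that add atoms: none
Why: Steglich esterification gives the Horner–Wadsworth–Emmons reagent carrying the fluoride-labile ester.

Step 9
Reactants: 10 4-[(1S,2S,4aR,8aR)-2-hydroxy-2,8a-dimethyl-5-methylidenedecahydronaphthalen-1-yl]butan-2-one; 13 2-(trimethylsilyl)ethyl (diethoxyphosphoryl)acetate
Product: 14 2-(trimethylsilyl)ethyl (2E)-5-[(1S,2S,4aR,8aR)-2-hydroxy-2,8a-dimethyl-5-methylidenedecahydronaphthalen-1-yl]-3-methylpent-2-enoate
Conditions: 13, NaH (2.5 equiv each), THF, 0 °C; then 10, 0 → 50 °C; chromatographic removal of the minor Z isomer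
Reagents that add atoms: none
Why: Horner–Wadsworth–Emmons olefination of the methyl ketone should favour the E enoate, with the larger C12 chain trans to the ester, and adds C14 and C15.

Step 10
Reactants: 14 2-(trimethylsilyl)ethyl (2E)-5-[(1S,2S,4aR,8aR)-2-hydroxy-2,8a-dimethyl-5-methylidenedecahydronaphthalen-1-yl]-3-methylpent-2-enoate
Product: 15 2-(trimethylsilyl)ethyl (3S)-5-[(1S,2S,4aR,8aR)-2-hydroxy-2,8a-dimethyl-5-methylidenedecahydronaphthalen-1-yl]-3-methylpentanoate
Conditions: Cu(OAc)2·H2O (5 mol %), (R)-DTBM-SEGPHOS (5 mol %), (EtO)2MeSiH (3 equiv), t-BuOH (2 equiv), toluene, 0 °C → rt; citric acid work-up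
Reagents that add atoms: none
Why: Copper hydride-catalysed asymmetric conjugate reduction of the β,β-disubstituted E-enoate delivers hydride to one enantioface under ligand control to set C13 (S), and should leave the unactivated C4=C19 alkene untouched.

Step 11
Reactants: 16 p-coumaric acid [(2E)-3-(4-hydroxyphenyl)prop-2-enoic acid]
Product: 18 (2E)-3-(4-{[tert-butyl(dimethyl)silyl]oxy}phenyl)prop-2-enoic acid, via bis-TBS coumarate 17 (not isolated)
Conditions: TBSCl (2.3 equiv), imidazole, DMF, rt; then AcOH/THF/H2O, rt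
Reagents that add atoms: tert-butyldimethylsilyl chloride, CC(C)(C)[Si](C)(C)Cl
Why: Silylation of both acidic groups followed by selective hydrolysis of the labile silyl ester leaves the phenol protected as the aryl TBS ether.

Step 12
Reactants: 18 (2E)-3-(4-{[tert-butyl(dimethyl)silyl]oxy}phenyl)prop-2-enoic acid
Product: 19 chloromethyl (2E)-3-(4-{[tert-butyl(dimethyl)silyl]oxy}phenyl)prop-2-enoate
Conditions: ClCH2OSO2Cl, NaHCO3, Bu4NHSO4 (cat.), CH2Cl2/H2O, 0 °C → rt
Reagents that add atoms: chloromethyl chlorosulfate, ClCOS(=O)(=O)Cl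
Why: Phase-transfer O-alkylation of the carboxylate with chloromethyl chlorosulfate displaces chlorosulfate, the better leaving group, and is the standard route to chloromethyl esters.

Step 13
Reactants: 19 chloromethyl (2E)-3-(4-{[tert-butyl(dimethyl)silyl]oxy}phenyl)prop-2-enoate
Product: 20 iodomethyl (2E)-3-(4-{[tert-butyl(dimethyl)silyl]oxy}phenyl)prop-2-enoate
Conditions: NaI, acetone, rt, dark
Reagents that add atoms: sodium iodide, [Na+].[I-]
Why: Finkelstein exchange driven by precipitation of NaCl gives the more reactive iodomethyl ester.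

Step 14
Reactants: 15 2-(trimethylsilyl)ethyl (3S)-5-[(1S,2S,4aR,8aR)-2-hydroxy-2,8a-dimethyl-5-methylidenedecahydronaphthalen-1-yl]-3-methylpentanoate; 20 iodomethyl (2E)-3-(4-{[tert-butyl(dimethyl)silyl]oxy}phenyl)prop-2-enoate
Product: 21 2-(trimethylsilyl)ethyl (3S)-5-[(1S,2S,4aS,5S,8aR)-5-({[(2E)-3-(4-{[tert-butyl(dimethyl)silyl]oxy}phenyl)prop-2-enoyl]oxy}methyl)-2-hydroxy-2,5,8a-trimethyldecahydronaphthalen-1-yl]-3-methylpentanoate
Conditions: Mn(dpm)3 (25 mol %), Ni(acac)2 (10 mol %), PhSiH3 (2 equiv), HFIP (2 equiv), K2CO3 (1.5 equiv), 20 (2.5 equiv), DCE/propylene carbonate, rt, Ar, dark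
Reagents that add atoms: none
Why: Proposed new method: Mn(dpm)3/PhSiH3 gives a manganese hydride that transfers H• to the terminal carbon (C19) of the C4=C19 alkene, the only alkene in 15, creating the C19 methyl and a tertiary C4 radical, while nickel(0) adds oxidatively to the C–I bond of 20, captures the C4 radical and releases the C4–CH2O bond by reductive elimination from Ni(III), and electron transfer from Mn(II) to Ni(I) regenerates both catalysts. The closest known reaction type is the Mn/Ni dual-catalytic Markovnikov hydroalkylation of 1,1-disubstituted alkenes with primary alkyl iodides that forms quaternary carbons; new here is an acyloxymethyl iodide as the electrophile, whose organometallic viability is suggested by the stable (acyloxymethyl)zinc and -copper reagents. No ring is closed. The only new stereocentre, C4, is set by the substrate: the axial C10 methyl is 1,3-syn-axial to the axial lobe of the C4 radical, so the bulky nickel fragment should bond on the equatorial face, which places C18 equatorial and leaves the C19 methyl axial as in the target. The step needs H-atom transfer to C4=C19 in preference to the cinnamate alkene of 20, and cross- in preference to homo-coupling; the first should follow from the cinnamate being 1,2-disubstituted, electron-poor and a poor acceptor for a tertiary radical (aryl on its β-carbon), the second from nickel taking the primary iodide while the tertiary radical stays free, helped by an excess of 20. The tertiary C8–OH, the TMSE ester and the aryl silyl ether should be spectators.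

Step 15
Reactants: 21 (C8 tertiary alcohol from step 14)
Product: 22 2-(trimethylsilyl)ethyl (3S)-5-[(1R,4aS,5S,8aS)-5-({[(2E)-3-(4-{[tert-butyl(dimethyl)silyl]oxy}phenyl)prop-2-enoyl]oxy}methyl)-5,8a-dimethyl-2-methylidenedecahydronaphthalen-1-yl]-3-methylpentanoate
Conditions: SOCl2 (1.5 equiv), pyridine, CH2Cl2, −78 → −40 °C
Reagents that add atoms: none
Why: In this E2 dehydration through the chlorosulfite the equatorial C8–O bond has no anti-periplanar ring hydrogen, so pyridine should remove a proton from the axial C17 methyl and give the exocyclic C8=C17 alkene preferentially (the known behaviour of 8-hydroxylabdanes with an equatorial hydroxyl), while both esters and the aryl silyl ether are inert.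

Step 16
Reactants: 22 (bis-protected 8(17)-ene from step 15)
Product: 23 (3S)-5-[(1R,4aS,5S,8aS)-5-({[(2E)-3-(4-hydroxyphenyl)prop-2-enoyl]oxy}methyl)-5,8a-dimethyl-2-methylidenedecahydronaphthalen-1-yl]-3-methylpentanoic acid (target)
Conditions: TBAF (4 equiv), THF, 0 °C → rt; 1 M HCl to pH 3
Reagents that add atoms: none
Why: Fluoride cleaves the aryl silyl ether and, by β-elimination with loss of ethene and Me3SiF, the 2-(trimethylsilyl)ethyl ester in one operation, and should not touch the hindered, phenoxide-deactivated coumarate ester or the alkenes.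

Compound list
1 | geranyl bromide | CC(C)=CCC/C(C)=C/CBr | starting material
2 | methyl (4E)-5,9-dimethyldeca-4,8-dienoate | CC(C)=CCC/C(C)=C/CCC(=O)OC | intermediate
3 | methyl (4E,8E)-10-hydroxy-5,9-dimethyldeca-4,8-dienoate | OC/C(C)=C/CC/C(C)=C/CCC(=O)OC | intermediate
4 | methyl (4E,8E)-10-bromo-5,9-dimethyldeca-4,8-dienoate | BrC/C(C)=C/CC/C(C)=C/CCC(=O)OC | intermediate
5 | (4-bromobut-1-yn-1-yl)trimethylsilane | C[Si](C)(C)C#CCCBr | starting material
6 | [4-(trimethylsilyl)but-3-yn-1-yl]magnesium bromide | C[Si](C)(C)C#CCC[Mg]Br | intermediate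
7 | methyl (4E,8E)-5,9-dimethyl-14-(trimethylsilyl)tetradeca-4,8-dien-13-ynoate | C[Si](C)(C)C#CCCC/C(C)=C/CC/C(C)=C/CCC(=O)OC | intermediate
8 | (4E,8E)-5,9-dimethyltetradeca-4,8-dien-13-ynoic acid | C#CCCC/C(C)=C/CC/C(C)=C/CCC(=O)O | intermediate
9 | (4aS,6aR,10aR,10bS)-4a,10a-dimethyl-7-methylidenedodecahydro-3H-benzo[f]chromen-3-one | C[C@]13CC[C@@H]2C(=C)CCC[C@@]2(C)[C@@H]1CCC(=O)O3 | intermediate
10 | 4-[(1S,2S,4aR,8aR)-2-hydroxy-2,8a-dimethyl-5-methylidenedecahydronaphthalen-1-yl]butan-2-one | C[C@]1(O)CC[C@@H]2C(=C)CCC[C@@]2(C)[C@@H]1CCC(C)=O | intermediate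
11 | (diethoxyphosphoryl)acetic acid | CCOP(=O)(CC(=O)O)OCC | starting material
12 | 2-(trimethylsilyl)ethanol | C[Si](C)(C)CCO | starting material
13 | 2-(trimethylsilyl)ethyl (diethoxyphosphoryl)acetate | CCOP(=O)(CC(=O)OCC[Si](C)(C)C)OCC | intermediate
14 | 2-(trimethylsilyl)ethyl (2E)-5-[(1S,2S,4aR,8aR)-2-hydroxy-2,8a-dimethyl-5-methylidenedecahydronaphthalen-1-yl]-3-methylpent-2-enoate | C[C@]1(O)CC[C@@H]2C(=C)CCC[C@@]2(C)[C@@H]1CC/C(C)=C/C(=O)OCC[Si](C)(C)C | intermediate
15 | 2-(trimethylsilyl)ethyl (3S)-5-[(1S,2S,4aR,8aR)-2-hydroxy-2,8a-dimethyl-5-methylidenedecahydronaphthalen-1-yl]-3-methylpentanoate | C[C@]1(O)CC[C@@H]2C(=C)CCC[C@@]2(C)[C@@H]1CC[C@H](C)CC(=O)OCC[Si](C)(C)C | intermediate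
16 | p-coumaric acid | OC(=O)/C=C/c1ccc(O)cc1 | starting material
17 | tert-butyl(dimethyl)silyl (2E)-3-(4-{[tert-butyl(dimethyl)silyl]oxy}phenyl)prop-2-enoate | CC(C)(C)[Si](C)(C)OC(=O)/C=C/c1ccc(O[Si](C)(C)C(C)(C)C)cc1 | intermediate
18 | (2E)-3-(4-{[tert-butyl(dimethyl)silyl]oxy}phenyl)prop-2-enoic acid | OC(=O)/C=C/c1ccc(O[Si](C)(C)C(C)(C)C)cc1 | intermediate
19 | chloromethyl (2E)-3-(4-{[tert-butyl(dimethyl)silyl]oxy}phenyl)prop-2-enoate | ClCOC(=O)/C=C/c1ccc(O[Si](C)(C)C(C)(C)C)cc1 | intermediate
20 | iodomethyl (2E)-3-(4-{[tert-butyl(dimethyl)silyl]oxy}phenyl)prop-2-enoate | ICOC(=O)/C=C/c1ccc(O[Si](C)(C)C(C)(C)C)cc1 | intermediate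
21 | 2-(trimethylsilyl)ethyl (3S)-5-[(1S,2S,4aS,5S,8aR)-5-({[(2E)-3-(4-{[tert-butyl(dimethyl)silyl]oxy}phenyl)prop-2-enoyl]oxy}methyl)-2-hydroxy-2,5,8a-trimethyldecahydronaphthalen-1-yl]-3-methylpentanoate | C[C@]1(O)CC[C@@H]2[C@@](C)(COC(=O)/C=C/c3ccc(O[Si](C)(C)C(C)(C)C)cc3)CCC[C@@]2(C)[C@@H]1CC[C@H](C)CC(=O)OCC[Si](C)(C)C | intermediate
22 | 2-(trimethylsilyl)ethyl (3S)-5-[(1R,4aS,5S,8aS)-5-({[(2E)-3-(4-{[tert-butyl(dimethyl)silyl]oxy}phenyl)prop-2-enoyl]oxy}methyl)-5,8a-dimethyl-2-methylidenedecahydronaphthalen-1-yl]-3-methylpentanoate | C=C1CC[C@@H]2[C@@](C)(COC(=O)/C=C/c3ccc(O[Si](C)(C)C(C)(C)C)cc3)CCC[C@@]2(C)[C@@H]1CC[C@H](C)CC(=O)OCC[Si](C)(C)C | intermediate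
23 | (3S)-5-[(1R,4aS,5S,8aS)-5-({[(2E)-3-(4-hydroxyphenyl)prop-2-enoyl]oxy}methyl)-5,8a-dimethyl-2-methylidenedecahydronaphthalen-1-yl]-3-methylpentanoic acid | C=C1CC[C@@H]2[C@@](C)(COC(=O)/C=C/c3ccc(O)cc3)CCC[C@@]2(C)[C@@H]1CC[C@H](C)CC(=O)O | target

Total step count: 16. Longest linear sequence: 12 steps (1–7, 9, 10, 14, 15, 16).

Steps most likely to fail

1. Step 14 (Proposed new method). The C4 radical may be quenched by a second hydrogen atom (net hydrogenation of C4=C19), or the manganese hydride may attack the cinnamate alkene or reduce the C–I bond of 20 faster than nickel joins the partners. The fallback uses known chemistry, sets out from 15 and comes back at 21. A cobalt–salen/PhSiH3 hydrogen-atom-transfer reductive coupling of the alkene with O-benzyl (phenylsulfonyl)formaldoxime should form the C4–C18 bond on the same equatorial face and give 2-(trimethylsilyl)ethyl (3S)-5-[(1S,2S,4aS,5S,8aR)-5-[(E)-(benzyloxyimino)methyl]-2-hydroxy-2,5,8a-trimethyldecahydronaphthalen-1-yl]-3-methylpentanoate F1. Acid-catalysed exchange with aqueous formaldehyde should free 2-(trimethylsilyl)ethyl (3S)-5-[(1S,2S,4aS,5S,8aR)-5-formyl-2-hydroxy-2,5,8a-trimethyldecahydronaphthalen-1-yl]-3-methylpentanoate F2. NaBH4 should then give 2-(trimethylsilyl)ethyl (3S)-5-[(1S,2S,4aS,5S,8aR)-2-hydroxy-5-(hydroxymethyl)-2,5,8a-trimethyldecahydronaphthalen-1-yl]-3-methylpentanoate F3, whose primary alcohol is esterified with acid 18 (EDC, DMAP) to return to 21.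

2. Step 6. Enantiofacial control in the alkyne activation and first ring closure may be poor, or the cascade may stop by proton loss after ring A instead of closing ring B and the lactone. The fallback sets out from 8 and comes back at 9. Cyclisation with an achiral cationic gold(I) complex (JohnPhosAu(MeCN)SbF6) gives the racemate, that is 9 together with (4aR,6aS,10aS,10bR)-4a,10a-dimethyl-7-methylidenedodecahydro-3H-benzo[f]chromen-3-one F4. The absolute configuration then comes from resolution by preparative chromatography on a chiral stationary phase instead of from the catalyst.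

3. Step 9. Olefination of the hindered methyl ketone may be slow, E/Z control incomplete, and the C8 alkoxide may add to the new enoate. Since E and Z enoates are reduced to opposite C13 configurations in step 10, each of these erodes C13. The fallback sets out from 9, replaces steps 7, 9 and 10, and comes back at 15. DIBAL-H at −78 °C reduces the lactone to (4aS,6aR,10aR,10bS)-4a,10a-dimethyl-7-methylidenedodecahydro-1H-benzo[f]chromen-3-ol F5 (lactol, both C3 epimers). Horner–Wadsworth–Emmons reaction of its open hydroxy-aldehyde form with 13 (LiCl, DBU, MeCN) gives geometrically pure 2-(trimethylsilyl)ethyl (2E)-5-[(1S,2S,4aR,8aR)-2-hydroxy-2,8a-dimethyl-5-methylidenedecahydronaphthalen-1-yl]pent-2-enoate F6. Copper-catalysed asymmetric conjugate addition of MeMgBr (CuI/Tol-BINAP, t-BuOMe, −20 °C) then installs C16 and sets C13 by C–C instead of C–H bond formation, giving 15.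

Further compounds
F1 | step 14 | 2-(trimethylsilyl)ethyl (3S)-5-[(1S,2S,4aS,5S,8aR)-5-[(E)-(benzyloxyimino)methyl]-2-hydroxy-2,5,8a-trimethyldecahydronaphthalen-1-yl]-3-methylpentanoate | C[C@]1(O)CC[C@@H]2[C@@](C)(/C=N/OCc3ccccc3)CCC[C@@]2(C)[C@@H]1CC[C@H](C)CC(=O)OCC[Si](C)(C)C
F2 | step 14 | 2-(trimethylsilyl)ethyl (3S)-5-[(1S,2S,4aS,5S,8aR)-5-formyl-2-hydroxy-2,5,8a-trimethyldecahydronaphthalen-1-yl]-3-methylpentanoate | C[C@]1(O)CC[C@@H]2[C@@](C)(C=O)CCC[C@@]2(C)[C@@H]1CC[C@H](C)CC(=O)OCC[Si](C)(C)C
F3 | step 14 | 2-(trimethylsilyl)ethyl (3S)-5-[(1S,2S,4aS,5S,8aR)-2-hydroxy-5-(hydroxymethyl)-2,5,8a-trimethyldecahydronaphthalen-1-yl]-3-methylpentanoate | C[C@]1(O)CC[C@@H]2[C@@](C)(CO)CCC[C@@]2(C)[C@@H]1CC[C@H](C)CC(=O)OCC[Si](C)(C)C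
F4 | step 6 | (4aR,6aS,10aS,10bR)-4a,10a-dimethyl-7-methylidenedodecahydro-3H-benzo[f]chromen-3-one | C[C@@]13CC[C@H]2C(=C)CCC[C@]2(C)[C@H]1CCC(=O)O3
F5 | step 9 | (4aS,6aR,10aR,10bS)-4a,10a-dimethyl-7-methylidenedodecahydro-1H-benzo[f]chromen-3-ol | C[C@]13CC[C@@H]2C(=C)CCC[C@@]2(C)[C@@H]1CCC(O)O3
F6 | step 9 | 2-(trimethylsilyl)ethyl (2E)-5-[(1S,2S,4aR,8aR)-2-hydroxy-2,8a-dimethyl-5-methylidenedecahydronaphthalen-1-yl]pent-2-enoate | C[C@]1(O)CC[C@@H]2C(=C)CCC[C@@]2(C)[C@@H]1CC/C=C/C(=O)OCC[Si](C)(C)C
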